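## Analysis of the target

Compound 34 joins two rings through the methylene C7. Ring A is a 4-methoxycyclohexane-1,3-dione drawn as its enol (A1 ketone, A2 the alkylated sp2 carbon, A3 the enol carbon, A4 the methoxy carbon). Ring B is a cyclopentene (B1 methine carrying C7, B2 the sp2 carbon carrying the side chain, B3 =CH, B4 CH2, B5 the methyl carbinol), and B2 carries the chain D1(CH3)=D2H–D3H2–CH=C(CH3)2. There are three stereocentres: A4 (S), which is remote and has to be set independently, and the vicinal pair B1 (R) and B5 (S), with C7 and the tertiary hydroxyl cis on ring B. The D1=D2 alkene is trisubstituted and Z (B2 and D3 on the same side), conjugated with B2=B3 and separated from the prenyl alkene by the doubly allylic D3. Sensitive groups are the acidic, ambident enolised dione with its enolisable α-methoxy centre, the tertiary alcohol, and the conjugated Z-diene, which can isomerise or be protonated. The hard points are the Z-trisubstituted alkene inside a 1,3-diene, the adjacent fully substituted carbinol and allylic methine on a five-membered ring, and the union of C7 with A2 without O-alkylation. The plan rests on the fact that B2, B3, D1 and D2 form a 1-alkenylcyclopentene, the product of skeletal rearrangement of a 1,6-enyne whose alkyne is B2≡D1 (carrying the D1 methyl) and whose tether B1–B5–B4 ends in a Z-alkene B3=D2 that already carries D3 and the prenyl end.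

## Retrosynthetic reasoning

34 from 33. The last step only unmasks. The enolised dione is carried as its methyl enol ether and the tertiary alcohol as a silyl ether, because the free dione would quench or mislead every organometallic step. One mild aqueous acid treatment has to remove both.

33 from 31 and 32 (32 from 22). The C7–A2 bond is cut. A4 can neither direct nor be directed by B1 and B5, so the two halves are best made separately. Cutting here gives an sp3 nucleophile at C7 and an sp2 electrophile at A2, which avoids O-alkylation of a dione. The forward coupling has to outrun β-hydride elimination towards B1.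

31 back to 23. Ring A is opened at A2–A3 (intramolecular Claisen condensation of 28) and at A1–A2 (methyl addition to the amide 27). Five ring carbons and the A4 stereocentre then come from L-glutamic acid 23 through the lactone acid 24, whose formation retains configuration. Compounds 25 and 26 differentiate the two carboxyl ends, 29 is the dione, and 30 its enol ether.

22 back to 19. These are functional-group changes: the iodide 22 comes from the diol 20 by way of 21, and 20 from the silylene 19.

19 from 18 (key disconnection). B2–B3 and D1=D2 are cut and B3=D2 is restored, which opens ring B to the enyne 18. This is chosen because it replaces the difficult Z-trisubstituted alkene by an easily made Z-disubstituted one and makes ring B in the same step. The forward reaction needs exo closure and faithful transfer of alkene geometry.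

18 from 14 and 17 (17 from 16, 16 from 15). The Z-alkene B3=D2 is cut by a Wittig disconnection. A non-stabilised ylide reliably gives the Z isomer and brings in the prenyl end in one piece.

14 back to 11. The aldehyde 14 comes from the alcohol 13, and 13 from the silyl ether 12. The silylene of 12 ties the 1,3-diol of 11 into a six-membered ring that protects both oxygens and holds alkyne and alkene arm gauche.

11 from 6 and 9 (9 from 7). The B1–B2 bond is cut. An alkynyl anion opens the epoxide at its only SN2-accessible carbon with inversion, which sets B1 relative to B5.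

6 from 5. Sharpless epoxidation sets B5 in the absolute sense. The Z geometry of 5 together with the later anti opening gives the cis relation of C7 and the hydroxyl.

5 back to 1. The Z-trisubstituted allylic alcohol 5 comes from the lactone 1 through 2 and 3. The ring of 1 enforces the geometry, so no stereoselective olefination is needed.

## Alternatives that were turned down

Alternative 1: Ring B is disconnected at B1–B5 to a furan. The racemic furylcarbinol A2 would ionise under a chiral BINOL-derived phosphoric acid in wet solvent, be hydrated at the methyl-bearing furan carbon, open to a hydroxypentadienyl cation and close by conrotatory 4π cyclisation to the cyclopentenone A1.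
- For: it is a very short, enantioconvergent entry to both ring B stereocentres from a cheap furan. On speed to the ring B core it is stronger than the chosen route.
- Against: nothing in A2 secures which of hydroxyl and methyl turns outward at the fully substituted terminus, and the rearrangement normally places the new hydroxyl trans to the neighbouring substituent, whereas A1 needs them cis. Catalyst control of this hydrative variant at a fully substituted carbon would be an extrapolation.
- Against: A1 has its carbonyl at B2 and its alkene at B3=B4. It would need conjugate reduction, regioselective enol triflate formation next to an epimerisable B1 and a β-oxygen, and then coupling with a separately made Z-alkenyl fragment.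
- Comparison: the Z-diene is not addressed by the key step. The chosen strategy makes ring and Z-alkene together and sets the stereocentres by epoxide chemistry.

Alternative 2: Three bonds (A2–C7, C7–B1, O–B5) are cut at once. The dione 29 would condense with formaldehyde A5 to the methylene dione A4, which would add as a 1-oxadiene to the cyclopentene A6 to give the cycloadduct A3.
- For: it is the most convergent plan, it avoids any sp3–sp2 coupling, and the suprafacial addition gives the cis relation at B1 and B5 automatically. On step count to the full carbon skeleton it is stronger.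
- Against: A6 is an unactivated trisubstituted alkene, facial selectivity rests only on its allylic silyloxy group, and A4 can be intercepted by a second molecule of 29.
- Against: in A3 the tertiary oxygen is tied to the ring A enol as a dihydropyran. Opening this cyclic vinylogous ester at a tertiary carbon at the end runs against the tendency of the system to close.
- Against: the side chain would still have to be built at B2 from a silyloxy group, late and in the presence of ring A.
- Comparison: the chosen strategy keeps the tertiary alcohol and the enol apart throughout and installs the side chain before the rings are joined.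

Alternative 3: B2–D1 and D2–D3 are cut without ring closure. The alkenyl iodide A8 would be converted (t-BuLi, then MgBr2 and CuBr·SMe2) into an alkenylcopper that adds syn across propyne 7, and the Z-dienylcopper would be allylated by the bromide A9 to give A7.
- For: syn carbometalation is stereospecific by mechanism, so on certainty of the Z geometry it is stronger than the chosen key step.
- Against: ring B with both stereocentres and the iodide must be made beforehand by a separate multistep sequence, so the key step builds no ring.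
- Against: a hindered secondary alkenylcopper adds sluggishly to a gaseous alkyne, and allylation with A9 can occur at either allyl terminus.
- Comparison: the chosen strategy gives up some stereochemical certainty for step economy. Ring B, the B2–B3 bond and the Z-alkene come from one acyclic precursor whose two stereocentres derive from a single epoxidation.

Key step: step 11

Assumption: 34 is drawn as one enol tautomer of a 2-alkyl-4-methoxycyclohexane-1,3-dione; the tautomers interconvert, so the route aims at the dione as such.

Assumption: enol ether formation from the unsymmetrical dione 29 is taken to occur at the carbonyl remote from the methoxy-bearing carbon (giving 30); the regioisomeric enol ether would lead to the same dione after step 24.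

## Route

Step 1
Reactants: 1 4-methyl-5,6-dihydro-2H-pyran-2-one
Product: 2 (2Z)-5-hydroxy-N-methoxy-N,3-dimethylpent-2-enamide
Conditions: Me(MeO)NH·HCl, Me3Al, CH2Cl2, 0 °C → rt
Reagents that add atoms: N,O-dimethylhydroxylamine hydrochloride, CNOC.Cl
Why: Aluminium-amide aminolysis of a lactone (Weinreb amide formation); the alkene geometry is fixed by the ring of 1 and is not touched, so the Z-enamide should result, and it is silylated at once to prevent re-lactonisation.

Step 2
Reactants: 2 (2Z)-5-hydroxy-N-methoxy-N,3-dimethylpent-2-enamide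
Product: 3 (2Z)-5-[(tert-butyldimethylsilyl)oxy]-N-methoxy-N,3-dimethylpent-2-enamide
Conditions: t-BuMe2SiCl, imidazole, DMF, 0 °C → rt
Reagents that add atoms: tert-butyldimethylsilyl chloride, CC(C)(C)[Si](C)(C)Cl
Why: Standard silylation of a primary alcohol; it removes the nucleophile that could re-close the lactone and differentiates the two chain ends.

Step 3
Reactants: 3 (2Z)-5-[(tert-butyldimethylsilyl)oxy]-N-methoxy-N,3-dimethylpent-2-enamide
Product: 5 (2Z)-5-[(tert-butyldimethylsilyl)oxy]-3-methylpent-2-en-1-ol, via (2Z)-5-[(tert-butyldimethylsilyl)oxy]-3-methylpent-2-enal 4 (not isolated)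
Conditions: i-Bu2AlH, THF, −78 °C; then MeOH, CeCl3·7H2O, NaBH4, −78 → 0 °C
Reagents that add atoms: none
Why: Hydride reduction of the Weinreb amide stops at the chelated hemiaminal, which releases the Z-enal 4 on quenching; immediate Luche reduction (1,2-selective) should avoid Z to E isomerisation of the enal.

Step 4
Reactants: 5 (2Z)-5-[(tert-butyldimethylsilyl)oxy]-3-methylpent-2-en-1-ol
Product: 6 [(2R,3S)-3-{2-[(tert-butyldimethylsilyl)oxy]ethyl}-3-methyloxiran-2-yl]methanol
Conditions: Ti(Oi-Pr)4 (10 mol%), D-(−)-diethyl tartrate (12 mol%), t-BuOOH, 4 Å MS, CH2Cl2, −20 °C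
Reagents that add atoms: tert-butyl hydroperoxide, CC(C)(C)OO
Why: Sharpless asymmetric epoxidation; the D-(−)-tartrate is the ligand that converts nerol-type Z-allylic alcohols into (2R,3S)-epoxy alcohols, which sets the carbinol centre (later B5) as S, and syn oxygen transfer keeps CH2OH and the silyloxyethyl arm cis.

Step 5
Reactants: 6 [(2R,3S)-3-{2-[(tert-butyldimethylsilyl)oxy]ethyl}-3-methyloxiran-2-yl]methanol; 7 propyne
Product: 11 (2S,3S)-5-[(tert-butyldimethylsilyl)oxy]-3-methyl-2-(prop-1-yn-1-yl)pentane-1,3-diol, via trimethylsilyl ether of the epoxy alcohol 8 (not isolated), via prop-1-yn-1-yllithium 9 (not isolated), via 1-O-trimethylsilyl adduct 10 (not isolated)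
Conditions: 6, n-BuLi, THF, −78 °C, then Me3SiCl, to 0 °C; added to 7/n-BuLi and BF3·OEt2, THF, −78 °C; then K2CO3, MeOH, 0 °C
Reagents that add atoms: none
Why: BF3-mediated alkynylation of an epoxide (Yamaguchi–Hirao alkynylation), an SN2 process; the carbinol carbon is fully substituted, so attack should occur at the secondary carbon with inversion, which sets B1 (S) while the C–O bond of B5 is retained. Transient O-silylation excludes Payne rearrangement and alkoxide-directed delivery, and the labile silyl group is removed in the work-up.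

Step 6
Reactants: 11 (2S,3S)-5-[(tert-butyldimethylsilyl)oxy]-3-methyl-2-(prop-1-yn-1-yl)pentane-1,3-diol
Product: 12 tert-butyl{2-[(4S,5S)-2,2-di-tert-butyl-4-methyl-5-(prop-1-yn-1-yl)-1,3,2-dioxasilinan-4-yl]ethoxy}dimethylsilane
Conditions: t-Bu2Si(OTf)2, 2,6-lutidine, CH2Cl2, 0 °C → rt
Reagents that add atoms: di-tert-butylsilyl bis(trifluoromethanesulfonate), CC(C)(C)[Si](OS(=O)(=O)C(F)(F)F)(OS(=O)(=O)C(F)(F)F)C(C)(C)C
Why: Silylene formation on a 1,3-diol; after the primary hydroxyl is silylated the remaining triflate closes intramolecularly onto the tertiary hydroxyl, and the six-membered ring holds the propynyl group and the future allyl arm gauche.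

Step 7
Reactants: 12 tert-butyl{2-[(4S,5S)-2,2-di-tert-butyl-4-methyl-5-(prop-1-yn-1-yl)-1,3,2-dioxasilinan-4-yl]ethoxy}dimethylsilane
Product: 13 2-[(4S,5S)-2,2-di-tert-butyl-4-methyl-5-(prop-1-yn-1-yl)-1,3,2-dioxasilinan-4-yl]ethan-1-ol
Conditions: PPTS (cat.), MeOH–CH2Cl2, rt
Reagents that add atoms: none
Why: Acid-catalysed methanolysis of a primary tert-butyldimethylsilyl ether; the hindered di-tert-butylsilylene of a 1,3-diol should tolerate these mildly acidic conditions.

Step 8
Reactants: 13 2-[(4S,5S)-2,2-di-tert-butyl-4-methyl-5-(prop-1-yn-1-yl)-1,3,2-dioxasilinan-4-yl]ethan-1-ol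
Product: 14 2-[(4S,5S)-2,2-di-tert-butyl-4-methyl-5-(prop-1-yn-1-yl)-1,3,2-dioxasilinan-4-yl]acetaldehyde
Conditions: Dess–Martin periodinane, NaHCO3, CH2Cl2, 0 °C → rt
Reagents that add atoms: none
Why: Dess–Martin oxidation under buffered, non-basic conditions should give the β-silyloxy aldehyde without β-elimination.

Step 9
Reactants: 15 5-bromo-2-methylpent-2-ene
Product: 16 (4-methylpent-3-en-1-yl)triphenylphosphonium bromide
Conditions: PPh3, MeCN, reflux
Reagents that add atoms: triphenylphosphine, c1ccc(cc1)P(c1ccccc1)c1ccccc1
Why: SN2 quaternisation of the phosphine by a primary bromide.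

Step 10
Reactants: 16 (4-methylpent-3-en-1-yl)triphenylphosphonium bromide; 14 2-[(4S,5S)-2,2-di-tert-butyl-4-methyl-5-(prop-1-yn-1-yl)-1,3,2-dioxasilinan-4-yl]acetaldehyde
Product: 18 (4S,5S)-2,2-di-tert-butyl-4-methyl-4-[(2Z)-6-methylhepta-2,5-dien-1-yl]-5-(prop-1-yn-1-yl)-1,3,2-dioxasilinane, via (4-methylpent-3-en-1-ylidene)triphenylphosphorane 17 (not isolated)
Conditions: 16, NaN(SiMe3)2, THF, 0 °C; then 14, −78 °C → rt
Reagents that add atoms: none
Why: Wittig olefination with a non-stabilised ylide under lithium-free conditions is kinetically Z-selective; the low temperature keeps the β-silyloxy aldehyde from enolising or eliminating.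

Step 11
Reactants: 18 (4S,5S)-2,2-di-tert-butyl-4-methyl-4-[(2Z)-6-methylhepta-2,5-dien-1-yl]-5-(prop-1-yn-1-yl)-1,3,2-dioxasilinane
Product: 19 (4aS,7aS)-2,2-di-tert-butyl-7a-methyl-5-[(2Z)-6-methylhepta-2,5-dien-2-yl]-4,4a,7,7a-tetrahydrocyclopenta[d][1,3,2]dioxasiline
Conditions: Ph3PAuCl (5 mol%), AgSbF6 (5 mol%), CH2Cl2, 0 °C → rt
Reagents that add atoms: none
Why: The cationic monovalent gold centre binds the alkyne B2≡D1, and B3 of the Z-alkene attacks B2 in a 5-exo-dig closure that forms ring B and a cyclopropyl gold carbene (cyclopropane B2–B3–D2, carbene at D1). D2 then shifts to the carbene carbon while its bonds to B2 and B3 are given up, so that B2=B3 and D1=D2 appear and the catalyst is released; the closest known reaction type is the gold- or platinum-catalysed single-cleavage skeletal rearrangement of 1,6-enynes to 1-alkenylcyclopentenes. Closure at D1 (6-endo) is disfavoured because D1 carries the methyl group and B3 has no substituent to stabilise charge. No stereocentre is formed: the two centres of 18 are not involved and become 4a and 7a of 19, cis-fused because propynyl and allyl arm were already cis on the dioxasilinane. The element to be controlled is the D1=D2 geometry: D3 is cis to B4 on the cyclopropane, the new ring forces B4 to turn away from D1 as B3–D2 opens, and D3 must then turn towards B2, which is the Z isomer (the outcome of a formal suprafacial [2+2] addition and conrotatory opening). The step needs exo selectivity, faithful transfer of geometry and chemoselectivity against the prenyl alkene. The ring-held, fully substituted tether should secure the first and the concerted shift at a non-stabilised secondary D2 the second. The third follows from the trans placement of carbene and prenyl arm on the cyclopropane and from the silyl protection of both oxygens.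

Step 12
Reactants: 19 (4aS,7aS)-2,2-di-tert-butyl-7a-methyl-5-[(2Z)-6-methylhepta-2,5-dien-2-yl]-4,4a,7,7a-tetrahydrocyclopenta[d][1,3,2]dioxasiline
Product: 20 (1S,2S)-2-(hydroxymethyl)-1-methyl-3-[(2Z)-6-methylhepta-2,5-dien-2-yl]cyclopent-3-en-1-ol
Conditions: HF·pyridine, pyridine, THF, 0 °C → rt
Reagents that add atoms: none
Why: Fluoride cleaves both Si–O bonds of the silylene; buffering with pyridine protects the diene and the tertiary alcohol from acid.

Step 13
Reactants: 20 (1S,2S)-2-(hydroxymethyl)-1-methyl-3-[(2Z)-6-methylhepta-2,5-dien-2-yl]cyclopent-3-en-1-ol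
Product: 21 (1S,2R)-2-(iodomethyl)-1-methyl-3-[(2Z)-6-methylhepta-2,5-dien-2-yl]cyclopent-3-en-1-ol
Conditions: I2, PPh3, imidazole, CH2Cl2, 0 °C
Reagents that add atoms: iodine, II
Why: Appel iodination; only the primary alcohol forms an alkoxyphosphonium ion that iodide can displace, the tertiary alcohol stays (the descriptor at B1 changes only because of the priority of iodine).

Step 14
Reactants: 21 (1S,2R)-2-(iodomethyl)-1-methyl-3-[(2Z)-6-methylhepta-2,5-dien-2-yl]cyclopent-3-en-1-ol
Product: 22 triethyl({(1S,2R)-2-(iodomethyl)-1-methyl-3-[(2Z)-6-methylhepta-2,5-dien-2-yl]cyclopent-3-en-1-yl}oxy)silane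
Conditions: Et3SiOTf, 2,6-lutidine, CH2Cl2, −78 → 0 °C
Reagents that add atoms: triethylsilyl trifluoromethanesulfonate, CC[Si](CC)(CC)OS(=O)(=O)C(F)(F)F
Why: Silylation of a tertiary alcohol with a silyl triflate and a hindered base; it removes the acidic proton before the organozinc reagent is made.

Step 15
Reactants: 23 L-glutamic acid
Product: 24 (2S)-5-oxooxolane-2-carboxylic acid
Conditions: NaNO2, aq. HCl, 0 °C → rt
Reagents that add atoms: none
Why: Diazotisation of the α-amino acid; the α-carboxylate displaces nitrogen and the γ-carboxylate opens the resulting α-lactone, two inversions, so the S configuration is retained.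

Step 16
Reactants: 24 (2S)-5-oxooxolane-2-carboxylic acid
Product: 25 tert-butyl (2S)-5-oxooxolane-2-carboxylate
Conditions: t-BuOC(=NH)CCl3, BF3·OEt2 (cat.), CH2Cl2–cyclohexane, rt
Reagents that add atoms: tert-butyl 2,2,2-trichloroacetimidate, CC(C)(C)OC(=N)C(Cl)(Cl)Cl
Why: Acid-catalysed esterification with a trichloroacetimidate under conditions that do not enolise the α-centre; the tert-butyl ester is chosen to resist the aluminium amide and the Grignard reagent of the next steps.

Step 17
Reactants: 25 tert-butyl (2S)-5-oxooxolane-2-carboxylate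
Product: 26 tert-butyl (2S)-2-hydroxy-5-[methoxy(methyl)amino]-5-oxopentanoate
Conditions: Me(MeO)NH·HCl, Me3Al, CH2Cl2, 0 °C → rt
Reagents that add atoms: N,O-dimethylhydroxylamine hydrochloride, CNOC.Cl
Why: Aluminium-amide opening of the γ-lactone (Weinreb amide formation); the lactone is the more electrophilic and less hindered acyl group, the tert-butyl ester should stay.

Step 18
Reactants: 26 tert-butyl (2S)-2-hydroxy-5-[methoxy(methyl)amino]-5-oxopentanoate
Product: 27 tert-butyl (2S)-2-methoxy-5-[methoxy(methyl)amino]-5-oxopentanoate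
Conditions: MeI, Ag2O, 4 Å MS, MeCN, rt, dark
Reagents that add atoms: iodomethane, CI
Why: Purdie methylation of an α-hydroxy ester under non-basic conditions, so the stereocentre is not enolised.

Step 19
Reactants: 27 tert-butyl (2S)-2-methoxy-5-[methoxy(methyl)amino]-5-oxopentanoate
Product: 28 tert-butyl (2S)-2-methoxy-5-oxohexanoate
Conditions: MeMgBr, THF, −78 → 0 °C
Reagents that add atoms: methylmagnesium bromide, C[Mg]Br
Why: Grignard addition to a Weinreb amide stops at the chelated tetrahedral intermediate and gives the methyl ketone; the tert-butyl ester is inert at low temperature.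

Step 20
Reactants: 28 tert-butyl (2S)-2-methoxy-5-oxohexanoate
Product: 29 (4S)-4-methoxycyclohexane-1,3-dione
Conditions: KOt-Bu, THF, 0 °C → rt; then aq. HCl to pH 3
Reagents that add atoms: none
Why: Intramolecular Claisen (Dieckmann-type) condensation; the methyl enolate of the ketone attacks the ester in a 6-exo-trig closure and the dione is held as its enolate, which shields it from further base, while the methoxy centre takes no part.

Step 21
Reactants: 29 (4S)-4-methoxycyclohexane-1,3-dione
Product: 30 (6S)-3,6-dimethoxycyclohex-2-en-1-one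
Conditions: HC(OMe)3, MeOH, TsOH (cat.), rt
Reagents that add atoms: trimethyl orthoformate, COC(OC)OC
Why: Acid-catalysed enol ether formation of a cyclic 1,3-dione; the carbonyl remote from the methoxy-bearing carbon is the less hindered and less deactivated one.

Step 22
Reactants: 30 (6S)-3,6-dimethoxycyclohex-2-en-1-one
Product: 31 (6S)-2-iodo-3,6-dimethoxycyclohex-2-en-1-one
Conditions: N-iodosuccinimide, CH2Cl2, 0 °C → rt
Reagents that add atoms: N-iodosuccinimide, O=C1CCC(=O)N1I
Why: Electrophilic iodination at the nucleophilic α-carbon of the vinylogous ester.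

Step 23
Reactants: 22 triethyl({(1S,2R)-2-(iodomethyl)-1-methyl-3-[(2Z)-6-methylhepta-2,5-dien-2-yl]cyclopent-3-en-1-yl}oxy)silane; 31 (6S)-2-iodo-3,6-dimethoxycyclohex-2-en-1-one
Product: 33 (6S)-3,6-dimethoxy-2-({(1R,5S)-5-methyl-2-[(2Z)-6-methylhepta-2,5-dien-2-yl]-5-[(triethylsilyl)oxy]cyclopent-2-en-1-yl}methyl)cyclohex-2-en-1-one, via primary alkylzinc iodide 32 (not isolated)
Conditions: 22, Zn dust (activated with BrCH2CH2Br, Me3SiCl), LiCl, THF, 40 °C; then 31, Pd(OAc)2 (4 mol%), SPhos (8 mol%), THF, rt
Reagents that add atoms: none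
Why: Direct zinc insertion into the primary C–I bond and Negishi sp3–sp2 coupling with the α-iodo enone; the bulky, electron-rich phosphine on zerovalent palladium favours reductive elimination over β-hydride elimination, and no stereocentre of either partner is touched.

Step 24
Reactants: 33 (6S)-3,6-dimethoxy-2-({(1R,5S)-5-methyl-2-[(2Z)-6-methylhepta-2,5-dien-2-yl]-5-[(triethylsilyl)oxy]cyclopent-2-en-1-yl}methyl)cyclohex-2-en-1-one
Product: 34 (4S)-3-hydroxy-4-methoxy-2-({(1R,5S)-5-hydroxy-5-methyl-2-[(2Z)-6-methylhepta-2,5-dien-2-yl]cyclopent-2-en-1-yl}methyl)cyclohex-2-en-1-one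
Conditions: 1 M aq. HCl, THF, 0 °C → rt
Reagents that add atoms: water, O
Why: Acid hydrolysis of the vinylogous methyl ester (addition of water at the β-carbon, loss of methanol) and of the triethylsilyl ether in one operation; the dione is written as the enol tautomer of the target.

## Compound list

1 | 4-methyl-5,6-dihydro-2H-pyran-2-one | CC1=CC(=O)OCC1 | starting material
2 | (2Z)-5-hydroxy-N-methoxy-N,3-dimethylpent-2-enamide | CON(C)C(=O)/C=C(/C)CCO | intermediate
3 | (2Z)-5-[(tert-butyldimethylsilyl)oxy]-N-methoxy-N,3-dimethylpent-2-enamide | CON(C)C(=O)/C=C(/C)CCO[Si](C)(C)C(C)(C)C | intermediate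
4 | (2Z)-5-[(tert-butyldimethylsilyl)oxy]-3-methylpent-2-enal | O=C/C=C(/C)CCO[Si](C)(C)C(C)(C)C | intermediate
5 | (2Z)-5-[(tert-butyldimethylsilyl)oxy]-3-methylpent-2-en-1-ol | OC/C=C(/C)CCO[Si](C)(C)C(C)(C)C | intermediate
6 | [(2R,3S)-3-{2-[(tert-butyldimethylsilyl)oxy]ethyl}-3-methyloxiran-2-yl]methanol | OC[C@H]1O[C@@]1(C)CCO[Si](C)(C)C(C)(C)C | intermediate
7 | propyne | CC#C | starting material
8 | {[(2R,3S)-3-{2-[(tert-butyldimethylsilyl)oxy]ethyl}-3-methyloxiran-2-yl]methoxy}trimethylsilane | C[Si](C)(C)OC[C@H]1O[C@@]1(C)CCO[Si](C)(C)C(C)(C)C | intermediate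
9 | prop-1-yn-1-yllithium | [Li]C#CC | intermediate
10 | (2S,3S)-5-[(tert-butyldimethylsilyl)oxy]-3-methyl-2-(prop-1-yn-1-yl)-1-[(trimethylsilyl)oxy]pentan-3-ol | CC#C[C@@H](CO[Si](C)(C)C)[C@@](C)(O)CCO[Si](C)(C)C(C)(C)C | intermediate
11 | (2S,3S)-5-[(tert-butyldimethylsilyl)oxy]-3-methyl-2-(prop-1-yn-1-yl)pentane-1,3-diol | CC#C[C@@H](CO)[C@@](C)(O)CCO[Si](C)(C)C(C)(C)C | intermediate
12 | tert-butyl{2-[(4S,5S)-2,2-di-tert-butyl-4-methyl-5-(prop-1-yn-1-yl)-1,3,2-dioxasilinan-4-yl]ethoxy}dimethylsilane | CC#C[C@H]1CO[Si](C(C)(C)C)(C(C)(C)C)O[C@@]1(C)CCO[Si](C)(C)C(C)(C)C | intermediate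
13 | 2-[(4S,5S)-2,2-di-tert-butyl-4-methyl-5-(prop-1-yn-1-yl)-1,3,2-dioxasilinan-4-yl]ethan-1-ol | CC#C[C@H]1CO[Si](C(C)(C)C)(C(C)(C)C)O[C@@]1(C)CCO | intermediate
14 | 2-[(4S,5S)-2,2-di-tert-butyl-4-methyl-5-(prop-1-yn-1-yl)-1,3,2-dioxasilinan-4-yl]acetaldehyde | CC#C[C@H]1CO[Si](C(C)(C)C)(C(C)(C)C)O[C@@]1(C)CC=O | intermediate
15 | 5-bromo-2-methylpent-2-ene | CC(C)=CCCBr | starting material
16 | (4-methylpent-3-en-1-yl)triphenylphosphonium bromide | CC(C)=CCC[P+](c1ccccc1)(c1ccccc1)c1ccccc1.[Br-] | intermediate
17 | (4-methylpent-3-en-1-ylidene)triphenylphosphorane | CC(C)=CCC=P(c1ccccc1)(c1ccccc1)c1ccccc1 | intermediate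
18 | (4S,5S)-2,2-di-tert-butyl-4-methyl-4-[(2Z)-6-methylhepta-2,5-dien-1-yl]-5-(prop-1-yn-1-yl)-1,3,2-dioxasilinane | CC#C[C@H]1CO[Si](C(C)(C)C)(C(C)(C)C)O[C@@]1(C)C/C=C\CC=C(C)C | intermediate
19 | (4aS,7aS)-2,2-di-tert-butyl-7a-methyl-5-[(2Z)-6-methylhepta-2,5-dien-2-yl]-4,4a,7,7a-tetrahydrocyclopenta[d][1,3,2]dioxasiline | CC(C)=CC/C=C(/C)C1=CC[C@]2(C)O[Si](C(C)(C)C)(C(C)(C)C)OC[C@H]12 | intermediate
20 | (1S,2S)-2-(hydroxymethyl)-1-methyl-3-[(2Z)-6-methylhepta-2,5-dien-2-yl]cyclopent-3-en-1-ol | CC(C)=CC/C=C(/C)C1=CC[C@](C)(O)[C@@H]1CO | intermediate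
21 | (1S,2R)-2-(iodomethyl)-1-methyl-3-[(2Z)-6-methylhepta-2,5-dien-2-yl]cyclopent-3-en-1-ol | CC(C)=CC/C=C(/C)C1=CC[C@](C)(O)[C@@H]1CI | intermediate
22 | triethyl({(1S,2R)-2-(iodomethyl)-1-methyl-3-[(2Z)-6-methylhepta-2,5-dien-2-yl]cyclopent-3-en-1-yl}oxy)silane | CC(C)=CC/C=C(/C)C1=CC[C@](C)(O[Si](CC)(CC)CC)[C@@H]1CI | intermediate
23 | L-glutamic acid | N[C@@H](CCC(=O)O)C(=O)O | starting material
24 | (2S)-5-oxooxolane-2-carboxylic acid | O=C1CC[C@H](O1)C(=O)O | intermediate
25 | tert-butyl (2S)-5-oxooxolane-2-carboxylate | O=C1CC[C@H](O1)C(=O)OC(C)(C)C | intermediate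
26 | tert-butyl (2S)-2-hydroxy-5-[methoxy(methyl)amino]-5-oxopentanoate | CON(C)C(=O)CC[C@H](O)C(=O)OC(C)(C)C | intermediate
27 | tert-butyl (2S)-2-methoxy-5-[methoxy(methyl)amino]-5-oxopentanoate | CON(C)C(=O)CC[C@H](OC)C(=O)OC(C)(C)C | intermediate
28 | tert-butyl (2S)-2-methoxy-5-oxohexanoate | CC(=O)CC[C@H](OC)C(=O)OC(C)(C)C | intermediate
29 | (4S)-4-methoxycyclohexane-1,3-dione | CO[C@H]1CCC(=O)CC1=O | intermediate
30 | (6S)-3,6-dimethoxycyclohex-2-en-1-one | CO[C@H]1CCC(OC)=CC1=O | intermediate
31 | (6S)-2-iodo-3,6-dimethoxycyclohex-2-en-1-one | CO[C@H]1CCC(OC)=C(I)C1=O | intermediate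
32 | ({(1R,5S)-5-methyl-2-[(2Z)-6-methylhepta-2,5-dien-2-yl]-5-[(triethylsilyl)oxy]cyclopent-2-en-1-yl}methyl)zinc iodide | CC(C)=CC/C=C(/C)C1=CC[C@](C)(O[Si](CC)(CC)CC)[C@@H]1C[Zn]I | intermediate
33 | (6S)-3,6-dimethoxy-2-({(1R,5S)-5-methyl-2-[(2Z)-6-methylhepta-2,5-dien-2-yl]-5-[(triethylsilyl)oxy]cyclopent-2-en-1-yl}methyl)cyclohex-2-en-1-one | CO[C@H]1CCC(OC)=C(C[C@@H]2C(/C(C)=C\CC=C(C)C)=CC[C@]2(C)O[Si](CC)(CC)CC)C1=O | intermediate
34 | (4S)-3-hydroxy-4-methoxy-2-({(1R,5S)-5-hydroxy-5-methyl-2-[(2Z)-6-methylhepta-2,5-dien-2-yl]cyclopent-2-en-1-yl}methyl)cyclohex-2-en-1-one | CO[C@H]1CCC(=O)C(C[C@@H]2C(/C(C)=C\CC=C(C)C)=CC[C@]2(C)O)=C1O | target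

## Step count and least certain steps

Total step count: 24. Longest linear sequence: 15 steps (1 to 34 through steps 1–8, 10–14, 23 and 24). The ring A branch from 23 has ten steps to 34, and the phosphonium salt is one step.

Step 11 (key step).
- What may go wrong: the internal alkyne combined with a Z-alkyl alkene goes beyond the cases on which the stereospecificity of this rearrangement rests. Geometry can leak if the cyclopropyl carbene opens stepwise to a cation at D2 that rotates before it migrates. A competing 1,2-shift would give the double-cleavage isomer, closure could turn 6-endo, and traces of strong acid from the silver salt could move the skipped alkene into conjugation.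
- Fallback: it sets out from aldehyde 14 and from salt 16 and comes back at 19. Intramolecular alkyne–carbonyl metathesis of 14 (AgSbF6 cat., ClCH2CH2Cl) closes ring B by oxetene formation and ring opening and should give the ring B methyl ketone F1. Salt 16 is converted with aqueous NaOH into the homoprenyl diphenylphosphine oxide F2. Lithiated F2 (n-BuLi, THF, −78 °C) is added to F1 in a Horner–Wittig addition, the β-hydroxy phosphine oxide diastereomers are separated, and the adduct with the relative configuration F3 undergoes stereospecific syn elimination with NaH in DMF to give 19. This gives up selectivity in the addition in return for a geometry that is fixed by the isolated adduct.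

Step 5.
- What may go wrong: loss of regiocontrol. Attack at the secondary carbon is slowed by the adjacent silyloxymethyl group, while the Lewis acid can ionise the epoxide towards the tertiary carbon and lead to attack there or to a 1,2-shift (semipinacol rearrangement).
- Fallback: it sets out from 6 and comes back at 12. Copper-catalysed opening of 6 with CH2=CHMgBr (CuI cat., THF, −20 °C), which for epoxy alcohols with a fully substituted distal carbon goes to the carbon next to the carbinol, should give the vinyl diol F4. Silylene formation as in step 6 gives the vinyl silylene F5, and ozonolysis (O3, then PPh3) gives the aldehyde F6. Ohira–Bestmann homologation (K2CO3, MeOH) gives the terminal alkyne F7, and C-methylation (n-BuLi, MeI) gives 12.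

Step 23.
- What may go wrong: slow transmetalation, so that β-hydride elimination from the alkylpalladium or protodezincation wins, and partial rearrangement of the homoallylic radical during zinc insertion.
- Fallback: it sets out from 22 and comes back at 33. Iodine–lithium exchange on 22 (t-BuLi, Et2O, −78 °C) and trapping with B-methoxy-9-BBN give, as its borate, the B-alkyl-9-BBN derivative F8. This is coupled with 31 in a B-alkyl Suzuki–Miyaura reaction (PdCl2(dppf), aq. K3PO4, DMF, rt).

Step 24.
- What may go wrong: before the vinylogous ester is cleaved, acid may protonate the diene. The consequences would be loss of the Z geometry, addition of the enol or the tertiary hydroxyl to the allyl cation, or dehydration.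
- Fallback: it sets out from 29 and 32 and comes back at 34. Mitsunobu O-alkylation of 29 with 2-(trimethylsilyl)ethanol gives the fluoride-labile enol ether F9, and iodination with N-iodosuccinimide gives the iodo enol ether F10. Negishi coupling with 32 as in step 23 gives the coupled enol ether F11, and TBAF buffered with AcOH in THF removes the silylethyl group by fragmentation and the silyl ether without any acid.

Step 20.
- What may go wrong: partial epimerisation of the α-methoxy centre by alkoxide while the enolate attacks the hindered tert-butyl ester only slowly, and incomplete cyclisation.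
- Fallback: it sets out from 28 and comes back at 29. Cleavage of the ester with CF3CO2H gives the keto acid F12, and esterification with C6F5OH and DCC gives the pentafluorophenyl ester F13. Soft enolisation (MgBr2·OEt2, i-Pr2NEt, CH2Cl2, rt) then brings about intramolecular C-acylation of the ketone under conditions too weakly basic to enolise the ester α-position.

## Further compounds

F1 | step 11 | 1-[(4aS,7aS)-2,2-di-tert-butyl-7a-methyl-4,4a,7,7a-tetrahydrocyclopenta[d][1,3,2]dioxasilin-5-yl]ethan-1-one | CC(=O)C1=CC[C@]2(C)O[Si](C(C)(C)C)(C(C)(C)C)OC[C@H]12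
F2 | step 11 | (4-methylpent-3-en-1-yl)diphenylphosphine oxide | CC(C)=CCCP(=O)(c1ccccc1)c1ccccc1
F3 | step 11 | (2S,3R)-2-[(4aS,7aS)-2,2-di-tert-butyl-7a-methyl-4,4a,7,7a-tetrahydrocyclopenta[d][1,3,2]dioxasilin-5-yl]-3-(diphenylphosphoryl)-6-methylhept-5-en-2-ol | CC(C)=CC[C@@H](P(=O)(c1ccccc1)c1ccccc1)[C@@](C)(O)C1=CC[C@]2(C)O[Si](C(C)(C)C)(C(C)(C)C)OC[C@H]12
F4 | step 5 | (2S,3S)-5-[(tert-butyldimethylsilyl)oxy]-2-ethenyl-3-methylpentane-1,3-diol | C=C[C@@H](CO)[C@@](C)(O)CCO[Si](C)(C)C(C)(C)C
F5 | step 5 | tert-butyl{2-[(4S,5S)-2,2-di-tert-butyl-5-ethenyl-4-methyl-1,3,2-dioxasilinan-4-yl]ethoxy}dimethylsilane | C=C[C@H]1CO[Si](C(C)(C)C)(C(C)(C)C)O[C@@]1(C)CCO[Si](C)(C)C(C)(C)C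
F6 | step 5 | (4S,5S)-2,2-di-tert-butyl-4-{2-[(tert-butyldimethylsilyl)oxy]ethyl}-4-methyl-1,3,2-dioxasilinane-5-carbaldehyde | O=C[C@H]1CO[Si](C(C)(C)C)(C(C)(C)C)O[C@@]1(C)CCO[Si](C)(C)C(C)(C)C
F7 | step 5 | tert-butyl{2-[(4S,5S)-2,2-di-tert-butyl-5-ethynyl-4-methyl-1,3,2-dioxasilinan-4-yl]ethoxy}dimethylsilane | C#C[C@H]1CO[Si](C(C)(C)C)(C(C)(C)C)O[C@@]1(C)CCO[Si](C)(C)C(C)(C)C
F8 | step 23 | 9-({(1R,5S)-5-methyl-2-[(2Z)-6-methylhepta-2,5-dien-2-yl]-5-[(triethylsilyl)oxy]cyclopent-2-en-1-yl}methyl)-9-borabicyclo[3.3.1]nonane | CC(C)=CC/C=C(/C)C1=CC[C@](C)(O[Si](CC)(CC)CC)[C@@H]1CB1C2CCCC1CCC2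
F9 | step 24 | (6S)-6-methoxy-3-[2-(trimethylsilyl)ethoxy]cyclohex-2-en-1-one | CO[C@H]1CCC(OCC[Si](C)(C)C)=CC1=O
F10 | step 24 | (6S)-2-iodo-6-methoxy-3-[2-(trimethylsilyl)ethoxy]cyclohex-2-en-1-one | CO[C@H]1CCC(OCC[Si](C)(C)C)=C(I)C1=O
F11 | step 24 | (6S)-6-methoxy-2-({(1R,5S)-5-methyl-2-[(2Z)-6-methylhepta-2,5-dien-2-yl]-5-[(triethylsilyl)oxy]cyclopent-2-en-1-yl}methyl)-3-[2-(trimethylsilyl)ethoxy]cyclohex-2-en-1-one | CO[C@H]1CCC(OCC[Si](C)(C)C)=C(C[C@@H]2C(/C(C)=C\CC=C(C)C)=CC[C@]2(C)O[Si](CC)(CC)CC)C1=O
F12 | step 20 | (2S)-2-methoxy-5-oxohexanoic acid | CC(=O)CC[C@H](OC)C(=O)O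
F13 | step 20 | pentafluorophenyl (2S)-2-methoxy-5-oxohexanoate | CC(=O)CC[C@H](OC)C(=O)Oc1c(F)c(F)c(F)c(F)c1F
A1 | alternative 1 | cis-4-hydroxy-5-{[(4-methoxyphenyl)methoxy]methyl}-4-methylcyclopent-2-en-1-one (hydroxyl and alkoxymethyl on the same face) | O=C1C=C[C@](C)(O)[C@@H]1COCc2ccc(OC)cc2
A2 | alternative 1 | rac-2-[(4-methoxyphenyl)methoxy]-1-(5-methylfuran-2-yl)ethan-1-ol | Cc1ccc(o1)C(O)COCc1ccc(OC)cc1
A3 | alternative 2 | cis-fused dihydropyran cycloadduct of the ring A vinylogous ester, bridged through C7 and oxygen to the silyloxy-methylcyclopentane | CO[C@H]1CCC2=C(C1=O)C[C@@H]3[C@@H](O[Si](C)(C)C(C)(C)C)CC[C@]3(C)O2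
A4 | alternative 2 | (4S)-4-methoxy-2-methylidenecyclohexane-1,3-dione | CO[C@H]1CCC(=O)C(=C)C1=O
A5 | alternative 2 | formaldehyde | C=O
A6 | alternative 2 | tert-butyldimethyl{[(1S)-3-methylcyclopent-2-en-1-yl]oxy}silane | CC1=C[C@@H](O[Si](C)(C)C(C)(C)C)CC1
A7 | alternative 3 | tert-butyl({(1S,5S)-5-methyl-2-[(2Z)-6-methylhepta-2,5-dien-2-yl]-5-[(triethylsilyl)oxy]cyclopent-2-en-1-yl}methoxy)dimethylsilane | CC(C)=CC/C=C(/C)C1=CC[C@](C)(O[Si](CC)(CC)CC)[C@@H]1CO[Si](C)(C)C(C)(C)C
A8 | alternative 3 | tert-butyl({(1S,5S)-2-iodo-5-methyl-5-[(triethylsilyl)oxy]cyclopent-2-en-1-yl}methoxy)dimethylsilane | IC1=CC[C@](C)(O[Si](CC)(CC)CC)[C@@H]1CO[Si](C)(C)C(C)(C)C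
A9 | alternative 3 | 1-bromo-3-methylbut-2-ene | CC(C)=CCBr
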